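**Retrosynthetic overview**

1. The cyclohexadienone is not built; it is unmasked last by methoxylative oxidative dearomatization of a para-(sec-alkyl), ortho-allyl phenol, followed by ester cleavage. No ring is formed in the route: both six-membered rings come from commercial arenes.
2. The ortho-allyl group comes from an aromatic Claisen rearrangement of an O-allyl group carried from the start.
3. The benzylic CH2 comes from deoxygenation of a ketone whose only job is to activate the neighbouring carbon.
4. Key disconnection: the bond between the ring-A aryl carbon and the side-chain methine. A racemic α-bromoketone (α-keto cation equivalent) is joined to an arylzinc under Ni/chiral pybox catalysis, stereoconvergently, which sets the methine stereocentre.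
5. Building blocks: propiovanillone, 4-bromo-3-methoxyphenol, allyl bromide.

Locants used below: C4 = quaternary ring carbon of the target, C8 = side-chain CH(CH3), C7 = benzylic CH2. The target is (4S,8R).

Assumption: the sense of induction of the Ni/pybox catalyst is assigned empirically; the ligand antipode that delivers (S)-9 is the one used (chiral HPLC check).

Assumption: only discrete species (Grignard reagent, arylzinc, tosylhydrazone, dienone pivalate) are numbered as non-isolated intermediates; fleeting mechanistic species are named in the Why lines.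

**Route**

Step 1
Reactants: 1 1-(4-hydroxy-3-methoxyphenyl)propan-1-one (propiovanillone)
Product: 2 2-methoxy-4-propanoylphenyl 2,2-dimethylpropanoate
Conditions: PivCl, Et3N, DMAP (cat.), CH2Cl2, 0 °C to rt
Reagents that add atoms: pivaloyl chloride, CC(C)(C)C(Cl)=O
Why: O-acylation of the phenol (nucleophilic acyl substitution) gives a pivalate that tolerates bromination, organozinc and 185 °C, and makes this ring too electron-poor to be attacked in the later iodine(III) oxidation.

Step 2
Reactants: 2 2-methoxy-4-propanoylphenyl 2,2-dimethylpropanoate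
Product: 3 rac-4-(2-bromopropanoyl)-2-methoxyphenyl 2,2-dimethylpropanoate
Conditions: CuBr2 (2.1 equiv), EtOAc/CHCl3, reflux
Reagents that add atoms: copper(II) bromide, Br[Cu]Br
Why: Copper(II)-mediated α-bromination of the aryl ethyl ketone through its enol turns the normally nucleophilic α-carbon into an electrophilic α-keto centre; the racemate is acceptable because the next step is stereoconvergent.

Step 3
Reactants: 4 4-bromo-3-methoxyphenol; 5 3-bromoprop-1-ene (allyl bromide)
Product: 6 1-bromo-2-methoxy-4-(prop-2-en-1-yloxy)benzene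
Conditions: K2CO3, acetone, reflux
Reagents that add atoms: none
Why: Williamson O-allylation of the phenoxide (SN2) installs the allyl group as an ether, which both protects the ring-A oxygen and is the precursor of the C-allyl group.

Step 4
Reactants: 6 1-bromo-2-methoxy-4-(prop-2-en-1-yloxy)benzene; 3 rac-4-(2-bromopropanoyl)-2-methoxyphenyl 2,2-dimethylpropanoate
Product: 9 2-methoxy-4-{(2S)-2-[2-methoxy-4-(prop-2-en-1-yloxy)phenyl]propanoyl}phenyl 2,2-dimethylpropanoate, via aryl Grignard reagent 7 (not isolated), via arylzinc iodide 8 (not isolated)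
Conditions: 6, Mg, THF; ZnI2; then 3, NiCl2·glyme (5 mol %), chiral pybox ligand (6.5 mol %), glyme/THF, −30 °C
Reagents that add atoms: none
Why: Nickel-catalysed stereoconvergent Negishi α-arylation of a racemic α-bromoketone (Fu type): halogen abstraction gives a planar α-keto radical, so both enantiomers of 3 pass through one chiral Ni(aryl)(alkyl) complex whose reductive elimination sets C8 as (S) under catalyst control; the ketone α-carbon reacts as an electrophile with an arene carbon that is itself a natural nucleophilic site, and the base-free conditions do not racemize the tertiary α-aryl centre.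

Step 5
Reactants: 9 2-methoxy-4-{(2S)-2-[2-methoxy-4-(prop-2-en-1-yloxy)phenyl]propanoyl}phenyl 2,2-dimethylpropanoate
Product: 11 2-methoxy-4-{(2R)-2-[2-methoxy-4-(prop-2-en-1-yloxy)phenyl]propyl}phenyl 2,2-dimethylpropanoate, via tosylhydrazone 10 (not isolated)
Conditions: TsNHNH2, PPTS (cat.), EtOH, 50 °C; then catecholborane, CHCl3, 0 °C; NaOAc·3H2O, reflux
Reagents that add atoms: none
Why: Caglioti-type reduction of the tosylhydrazone in Kabalka's catecholborane variant (hydride addition to C=N, loss of sulfinate, loss of N2 from the diazene) converts C=O into CH2 without a cation or enolate at C7, so C8 keeps its configuration (the descriptor changes from S to R only because the priorities change) and the allyl ether and pivalate survive.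

Step 6
Reactants: 11 2-methoxy-4-{(2R)-2-[2-methoxy-4-(prop-2-en-1-yloxy)phenyl]propyl}phenyl 2,2-dimethylpropanoate
Product: 12 4-{(2R)-2-[4-hydroxy-2-methoxy-5-(prop-2-en-1-yl)phenyl]propyl}-2-methoxyphenyl 2,2-dimethylpropanoate
Conditions: 1,2-dichlorobenzene, 185 °C, sealed tube
Reagents that add atoms: none
Why: Aromatic Claisen rearrangement ([3,3] shift, then tautomerization of the ortho-dienone) delivers the allyl group to the less hindered ortho carbon para to the methoxy group, as with 3,4-dioxygenated aryl allyl ethers; any minor isomer from migration between the two oxygens is removed by chromatography, and C8 is not involved.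

Step 7
Reactants: 12 4-{(2R)-2-[4-hydroxy-2-methoxy-5-(prop-2-en-1-yl)phenyl]propyl}-2-methoxyphenyl 2,2-dimethylpropanoate
Product: 14 (4S)-4-[(2R)-1-(4-hydroxy-3-methoxyphenyl)propan-2-yl]-4,5-dimethoxy-2-(prop-2-en-1-yl)cyclohexa-2,5-dien-1-one, via dienone pivalate 13 (not isolated)
Conditions: PhI(OAc)2 (1.0 equiv), MeOH, −20 to 0 °C; then K2CO3 (4 equiv), 0 °C to rt; aq. NH4Cl; chromatography
Reagents that add atoms: methanol, CO
Why: Iodine(III) oxidative dearomatization of the free phenol (aryloxy-iodane, then phenoxenium ion trapped by methanol at the alkyl-bearing para carbon) is the known route to 4-alkyl-4-methoxy-cyclohexadienones from para-alkyl, ortho-allyl, meta-alkoxy phenols, and the pivalate-bearing ring is inert; C4 is created with little induction from C8 (dr expected near 1:1), so the (4S,8R) isomer is obtained by chromatographic separation from its C4 epimer after base-mediated methanolysis of the aryl pivalate in the same pot.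

**Compound list**

1 | 1-(4-hydroxy-3-methoxyphenyl)propan-1-one | CCC(=O)c1ccc(O)c(OC)c1 | starting material
2 | 2-methoxy-4-propanoylphenyl 2,2-dimethylpropanoate | CCC(=O)c1ccc(OC(=O)C(C)(C)C)c(OC)c1 | intermediate
3 | rac-4-(2-bromopropanoyl)-2-methoxyphenyl 2,2-dimethylpropanoate | CC(Br)C(=O)c1ccc(OC(=O)C(C)(C)C)c(OC)c1 | intermediate
4 | 4-bromo-3-methoxyphenol | COc1cc(O)ccc1Br | starting material
5 | 3-bromoprop-1-ene (allyl bromide) | C=CCBr | starting material
6 | 1-bromo-2-methoxy-4-(prop-2-en-1-yloxy)benzene | COc1cc(OCC=C)ccc1Br | intermediate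
7 | [2-methoxy-4-(prop-2-en-1-yloxy)phenyl]magnesium bromide | COc1cc(OCC=C)ccc1[Mg]Br | intermediate
8 | [2-methoxy-4-(prop-2-en-1-yloxy)phenyl]zinc iodide | COc1cc(OCC=C)ccc1[Zn]I | intermediate
9 | 2-methoxy-4-{(2S)-2-[2-methoxy-4-(prop-2-en-1-yloxy)phenyl]propanoyl}phenyl 2,2-dimethylpropanoate | C[C@@H](c1ccc(OCC=C)cc1OC)C(=O)c1ccc(OC(=O)C(C)(C)C)c(OC)c1 | intermediate
10 | N-tosylhydrazone of 9, (2S) | C[C@@H](c1ccc(OCC=C)cc1OC)C(=NNS(=O)(=O)c1ccc(C)cc1)c1ccc(OC(=O)C(C)(C)C)c(OC)c1 | intermediate
11 | 2-methoxy-4-{(2R)-2-[2-methoxy-4-(prop-2-en-1-yloxy)phenyl]propyl}phenyl 2,2-dimethylpropanoate | C[C@H](Cc1ccc(OC(=O)C(C)(C)C)c(OC)c1)c1ccc(OCC=C)cc1OC | intermediate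
12 | 4-{(2R)-2-[4-hydroxy-2-methoxy-5-(prop-2-en-1-yl)phenyl]propyl}-2-methoxyphenyl 2,2-dimethylpropanoate | C[C@H](Cc1ccc(OC(=O)C(C)(C)C)c(OC)c1)c1cc(CC=C)c(O)cc1OC | intermediate
13 | 4-{(2R)-2-[(1S)-1,2-dimethoxy-4-oxo-5-(prop-2-en-1-yl)cyclohexa-2,5-dien-1-yl]propyl}-2-methoxyphenyl 2,2-dimethylpropanoate | C=CCC1=C[C@@](OC)([C@H](C)Cc2ccc(OC(=O)C(C)(C)C)c(OC)c2)C(OC)=CC1=O | intermediate
14 | (4S)-4-[(2R)-1-(4-hydroxy-3-methoxyphenyl)propan-2-yl]-4,5-dimethoxy-2-(prop-2-en-1-yl)cyclohexa-2,5-dien-1-one | C=CCC1=C[C@@](OC)([C@H](C)Cc2ccc(O)c(OC)c2)C(OC)=CC1=O | target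

**Step count**

Total steps: 7. Longest linear sequence: 6 (steps 1, 2, 4, 5, 6, 7).

**Three steps most likely to fail**

Step 4. The arylzinc carries an ortho-methoxy group and an allyl ether, which may lower conversion or ee in the chiral pybox manifold. The fallback sets out from 3 and 6 (through 8) and comes back at 9. It separates bond formation from stereocontrol: the same partners are coupled with an achiral Ni/bipyridine catalyst to give the racemic ketone F1. F1 is converted with LiHMDS and TMSCl (THF, −78 °C) into the trimethylsilyl enol ether F2. C8 is then set by catalytic enantioselective protonation of F2 (chiral N-triflyl thiophosphoramide, phenol as proton source, toluene), which gives 9.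

Step 5. Hydrazone formation on the hindered ketone may be slow, and an ene-hydrazine tautomer could erode the ee at C8. The fallback sets out from 9 and comes back at 11. NaBH4 (EtOH/THF, 0 °C) gives the benzylic alcohol F3 as a mixture of C7 epimers. Thiocarbonyldiimidazole with DMAP gives the imidazolyl thiocarbonate F4. Bu3SnH/AIBN (toluene, 90 °C) then removes the oxygen by Barton–McCombie deoxygenation through a C7 benzylic radical, which cannot epimerize C8, and gives 11.

Step 7. C4 is formed with almost no substrate control, and loss of the C8 hydrogen to a para-quinone methide is a possible side path. The fallback sets out from 12 and comes back at 13, which then goes through the K2CO3/MeOH stage of step 7. Hydroxylative dearomatization (PhI(OAc)2, MeCN/H2O, 0 °C) gives the two tertiary para-quinols, which are separated. The (4S)-para-quinol F5 is O-methylated (MeI, Ag2O) to 13. The (4R)-para-quinol F6 is returned to 12 by reductive rearomatization (Zn, AcOH) and recycled, so material is funnelled to the wanted C4 configuration.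

Further compounds
F1 | step 4 | rac-2-methoxy-4-{2-[2-methoxy-4-(prop-2-en-1-yloxy)phenyl]propanoyl}phenyl 2,2-dimethylpropanoate | CC(c1ccc(OCC=C)cc1OC)C(=O)c1ccc(OC(=O)C(C)(C)C)c(OC)c1
F2 | step 4 | 2-methoxy-4-{2-[2-methoxy-4-(prop-2-en-1-yloxy)phenyl]-1-[(trimethylsilyl)oxy]prop-1-en-1-yl}phenyl 2,2-dimethylpropanoate | CC(c1ccc(OCC=C)cc1OC)=C(O[Si](C)(C)C)c1ccc(OC(=O)C(C)(C)C)c(OC)c1
F3 | step 5 | 4-{(2S)-1-hydroxy-2-[2-methoxy-4-(prop-2-en-1-yloxy)phenyl]propyl}-2-methoxyphenyl 2,2-dimethylpropanoate (C1 epimers) | C[C@@H](c1ccc(OCC=C)cc1OC)C(O)c1ccc(OC(=O)C(C)(C)C)c(OC)c1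
F4 | step 5 | 4-{(2S)-1-[(1H-imidazol-1-ylcarbonothioyl)oxy]-2-[2-methoxy-4-(prop-2-en-1-yloxy)phenyl]propyl}-2-methoxyphenyl 2,2-dimethylpropanoate (C1 epimers) | C[C@@H](c1ccc(OCC=C)cc1OC)C(OC(=S)n1ccnc1)c1ccc(OC(=O)C(C)(C)C)c(OC)c1
F5 | step 7 | 4-{(2R)-2-[(1S)-1-hydroxy-2-methoxy-4-oxo-5-(prop-2-en-1-yl)cyclohexa-2,5-dien-1-yl]propyl}-2-methoxyphenyl 2,2-dimethylpropanoate | C=CCC1=C[C@@](O)([C@H](C)Cc2ccc(OC(=O)C(C)(C)C)c(OC)c2)C(OC)=CC1=O
F6 | step 7 | 4-{(2R)-2-[(1R)-1-hydroxy-2-methoxy-4-oxo-5-(prop-2-en-1-yl)cyclohexa-2,5-dien-1-yl]propyl}-2-methoxyphenyl 2,2-dimethylpropanoate | C=CCC1=C[C@](O)([C@H](C)Cc2ccc(OC(=O)C(C)(C)C)c(OC)c2)C(OC)=CC1=O
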